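The constants were chosen freely; what happens was integrated by code.

Slowness is what I test first: can this closed flask still be creeping at the end of 6.0 d?

    acidic substrate + free base ⇌ protonated base + anion, settled at all times (K1 = 0.40)
    electrophile + anion ⇌ target (K2 = 20 /M, k2 = 5.2 /M/h)
    acidic substrate ⇌ dormant form (K3 = 0.48, k3 = 0.042 /h)

acidic substrate 0.40 M; free base 0.440 M; electrophile 0.600 M; time 6.0 d

- share of the acidic substrate used up at 6.0 d
- target at 6.0 d, in percent of the acidic substrate charged

- what has gone from acidic substrate into another species counts as reacted, even if it can come back
- run time (flask): 6.0 d

The exchange of acidic substrate with dormant form relaxes, both directions together, with a half-life ln(2)/(k3 + k3/K3) = 5.35 h, far shorter than the run. The capture of anion reverses at k2/K2 = 0.260 /h, far faster than once per run. So I book this flask at balance, under thermodynamic control.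

The acidic substrate is the limiting reagent, so its moles make my ledger, with four entries: free, dormant, anion, target. The dormant entry is K3 times the free one. Steps in series multiply, so the first two constants give an overall constant G = 8.00 /M for acidic substrate + free base + electrophile ⇌ protonated base + target. This gives the partition ratio: [target]/[acidic substrate] = G[electrophile][free base]/[protonated base]. Control passes from acidic substrate to target where this ratio crosses unity.

I set the anion entry aside and try 0.220 M of protonated base, with the electrophile down by the same amount. The ratio is 3.04, and the ledger closes with 0.269 M of target, more than that protonated base can account for. Trying 0.293 M gives a ratio of 1.23 and 0.181 M of target, too little. With the anion entry left out, my estimate of the target therefore lies between 45.3% and 67.3% of the acidic substrate charged.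

The forecast is sharper: conv 75.1% (73.5% to 76.5%) and y_P 55.7% (54% to 57.5%), on the ground that it “treated the flask as fully equilibrated”.

The simulation gives a conversion of 75.1% and a target yield of 55.7% for this flask, as forecast. Its relaxation half-lives, each by its step alone, 0.223 d for the dormant exchange and 0.292 h for anion capture at 6.00 d, are short against 6.0 d. The partition ratio from this flask's final amounts is 2.24, and target over acidic substrate reads 2.24. The neighbour with 0.18 M of free base lies below the crossing at 0.220 M: its ratio is 0.789, and its acidic substrate holds 42.5% against 33.5% of target.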